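The earlier runs and the new flask were computed for substances that don't exist.

What needs explaining in these flasks is a leftover: the tris adduct, built by reagent from starting material through single and double product, stands above a plateau and then falls as it passes reversibly into its isomer.

| flask | starting material | reagent | temperature | remark | time |
|---|---|---|---|---|---|
| south-west | 10 mM | 2 equiv | 25 °C | the very flask that is asked about, followed so far |  |
| north-west | 10 mM | 2 equiv | 10 °C | run made earlier |  |
| flask | 10 mM | 2.00 equiv | 25 °C |  | 8.0 d |

| run | time / h | tris adduct / % |
|---|---|---|
| south-west | 12.0 | 32.0 |
| south-west | 25.0 | 24.6 |
| south-west | 40.0 | 19.5 |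
| south-west | 72.0 | 19.0 |
| south-west | 144 | 19.3 |
| north-west | 25.0 | 35.9 |
| north-west | 48.0 | 33.5 |
| north-west | 96.0 | 31.0 |
| north-west | 144 | 22.8 |
| north-west | 288 | 13.8 |

(each reading ± 1 percentage point)

- beta: at 8.0 d take out 90 % of the tris adduct then present, then wait 2.5 d
- alpha: at 8.0 d add reagent, 100 % of the amount charged, then wait 2.5 d
- delta: at 8.0 d raise the temperature by 15 K, then wait 2.5 d
- epsilon: change nothing and wait 2.5 d more

- tris adduct, in percent of the starting material first charged, at 8.0 d
- what to do for the largest gain in tris adduct; "none" if nothing gains more than 2 percentage points (beta / alpha / delta / epsilon / none)
- tris adduct present, with what was taken out counted in, in percent of the starting material first charged, after alpha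
- tris adduct present, with what was taken out counted in, in percent of the starting material first charged, after delta

- removed tris adduct is counted in
- the numbers in the tables scatter by 1 percentage point (one standard deviation)
- reactions considered so far: reagent + double product -> tris adduct + released group; starting material + reagent -> single product + released group; tris adduct <-> isomer of the product; reagent + single product -> double product + released group
- additions bring no volume worth counting

I take the south-west plateau as 19.0 %. The excess of tris adduct over it is 13 percentage points at 12.0 h and 5.6 points at 25.0 h, which gives 10.7 h. That is the number I carry: the time in which the tris adduct closes half its distance to the plateau, the relaxation half-life.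

Now the ladder. Building comes first: the first south-west reading is already the highest of that run, so I take building as largely over by 12.0 h. Relaxation is next. Slower again is the same relaxation in the north-west run, where the excess over the last reading gives roughly 91.8 h, a rough value because that last reading may not be the floor. The two runs lie 15 K apart, the same step as option delta, so I expect about 1.25 h after that rise. Last comes the look itself: 8.0 d is 17.9 half-lives, and the wait of 2.5 d is 5.61. So I expect thermodynamic rather than kinetic control of the pair at the look and after each option, and I commit to 19.1 % for now.

The forecast says 19.3 %, chooses alpha with 46 %, and gives 26 % for delta: “Tris then sits at isomerisation equilibrium”.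

The flask gives 18.6 %, and alpha gains most, reaching 40.5 %; delta reaches 33.6 %. The forecast's choice stands, and its two amounts part from the flask in opposite directions, by 5.5 points and 7.6 points.

    reagent + double product → tris adduct + released group (k = 95.0 L mol⁻¹ h⁻¹, Ea = 64.0 kJ mol⁻¹)
    starting material + reagent → single product + released group (k = 59.0 L mol⁻¹ h⁻¹, Ea = 43.0 kJ mol⁻¹)
    tris adduct ⇌ isomer of the product (K = 1.50, k = 0.0450 h⁻¹, Ea = 102 kJ mol⁻¹, ΔH = −71.0 kJ mol⁻¹)
    reagent + single product → double product + released group (k = 22.0 L mol⁻¹ h⁻¹, Ea = 50.0 kJ mol⁻¹)
    (constants at 25 °C)

In the flask, 8.0 d is 17.9 of the half-lives I estimated from the scattered readings, and at that time it holds tris adduct 18.6 % beside isomer of the product 27.9 %. Now take a neighbour flask, changed by being kept at 0 °C. From 10 °C that is 10 K further down, and carrying the factor 8.58 per 15 K gives my rough estimate of 385 h, longer than 8.0 d. By that estimate, which rests on readings, the neighbour flask has passed 0.499 of one half-life; at 8.0 d it holds tris adduct 35.3 % beside isomer of the product 6.31 %.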